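**Retrosynthetic overview**

- The C40 chain is cut at C11=C12 and C11'=C12' (two Wittig reactions) into the commercial C10 trienedial 18 and two C15 phosphonium salts: 16 (free hydroxyl, becomes ring A) and its triethylsilyl ether 17 (becomes ring B). The ring A ketone is made last, by oxidising the one unprotected allylic alcohol.
- Salts 16 and 17 come from (3S,6S)-3-acetoxy-α-ionone 14, and 14 from cyclohexenone 9 (the ring A skeleton with C7 as a silyloxymethyl group), so both end rings derive from 9.
- Key disconnection: bond C1–C2 of that carbocycle. Enabling feature: the ketone oxygen on C3 and the gem-dimethyl carbon C1 are 1,3-related across C2H2, and C4=C5 is cis in the ring. C1 can therefore be carried on that oxygen as a tertiary enol ether (the 2-methylidene-3,6-dihydro-2H-pyran 7) and moved from O to C2.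
- 7 comes from the unsaturated δ-lactone 6 (methylenation), 6 by ring-closing metathesis from the (S)-diol 3, and 3 from the Sharpless epoxide 2 of prenol opened by an isopropenyl cuprate. This sets C6; C3' follows by substrate-controlled reduction.
- Ring order: oxirane (temporary), then dihydropyranone (temporary), then the six-membered carbocycle by the O-to-C shift; the carbocycle is made once and serves ring A and ring B.

Key step: step 7

Remark: carotenoid locants are used for the ring atoms (C1 gem-dimethyl carbon, C3 oxygenated carbon, C6 stereocentre bearing C7); the C10 dialdehyde 18 is taken as a commercial building block; the C9 carbinol epimers formed in step 13 are carried on together because that centre is destroyed in step 14; salt 16 is divided, one part being silylated in step 15 and the other used unchanged in step 17.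

**Route**

Step 1
Reactants: 1 3-methylbut-2-en-1-ol (prenol)
Product: 2 (R)-(3,3-dimethyloxiran-2-yl)methanol
Conditions: Ti(OiPr)4 (5 mol %), D-(−)-diethyl tartrate (6 mol %), t-BuOOH, 4 Å molecular sieves, CH2Cl2, −20 °C
Reagents that add atoms: tert-butyl hydroperoxide, CC(C)(C)OO
Why: Sharpless asymmetric epoxidation of a trisubstituted allylic alcohol; the D-tartrate ligand directs oxygen to the face that gives the (R)-epoxide, the source of C6 in both end rings.

Step 2
Reactants: 2 (R)-(3,3-dimethyloxiran-2-yl)methanol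
Product: 3 (S)-3-methyl-2-(prop-1-en-2-yl)butane-1,3-diol
Conditions: CH2=C(CH3)MgBr (3 equiv), CuI (10 mol %), THF, −30 → 0 °C; aq NH4Cl
Reagents that add atoms: isopropenylmagnesium bromide, C=C(C)[Mg]Br
Why: Copper-catalysed Grignard opening of a 2,3-epoxy alcohol; SN2 attack at C2, the only epoxide carbon that is not fully substituted, occurs anti to the C–O bond, so the C–C bond forms with inversion and gives the (S)-1,3-diol.

Step 3
Reactants: 3 (S)-3-methyl-2-(prop-1-en-2-yl)butane-1,3-diol
Product: 4 (S)-3-({[tert-butyl(dimethyl)silyl]oxy}methyl)-2,4-dimethylpent-4-en-2-ol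
Conditions: TBSCl (1.05 equiv), imidazole, CH2Cl2, 0 °C
Reagents that add atoms: tert-butyldimethylsilyl chloride, CC(C)(C)[Si](C)(C)Cl
Why: Silylation, in which the primary hydroxyl reacts far faster than the hindered tertiary one.

Step 4
Reactants: 4 (S)-3-({[tert-butyl(dimethyl)silyl]oxy}methyl)-2,4-dimethylpent-4-en-2-ol
Product: 5 (S)-3-({[tert-butyl(dimethyl)silyl]oxy}methyl)-2,4-dimethylpent-4-en-2-yl prop-2-enoate
Conditions: acryloyl chloride, i-Pr2NEt, DMAP (0.2 equiv), CH2Cl2, 0 °C → rt
Reagents that add atoms: acryloyl chloride, C=CC(=O)Cl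
Why: DMAP-catalysed O-acylation of the tertiary alcohol with a small, reactive acid chloride installs the second alkene for ring closure.

Step 5
Reactants: 5 (S)-3-({[tert-butyl(dimethyl)silyl]oxy}methyl)-2,4-dimethylpent-4-en-2-yl prop-2-enoate
Product: 6 (S)-5-({[tert-butyl(dimethyl)silyl]oxy}methyl)-4,6,6-trimethyl-5,6-dihydro-2H-pyran-2-one
Conditions: second-generation Grubbs catalyst (5 mol %), toluene, 80 °C
Reagents that add atoms: none
Why: Ring-closing metathesis of the acrylate with the 1,1-disubstituted alkene, helped by the gem-dimethyl (Thorpe–Ingold) effect; the ring enforces the cis geometry of the new trisubstituted C4=C5 bond that the key step needs.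

Step 6
Reactants: 6 (S)-5-({[tert-butyl(dimethyl)silyl]oxy}methyl)-4,6,6-trimethyl-5,6-dihydro-2H-pyran-2-one
Product: 7 (S)-tert-butyl(dimethyl)[(2,2,4-trimethyl-6-methylidene-3,6-dihydro-2H-pyran-3-yl)methoxy]silane
Conditions: Cp2TiMe2 (2.5 equiv), toluene, 65 °C, dark; filtration through basic alumina
Reagents that add atoms: dimethyltitanocene, C[Ti](C)(C1C=CC=C1)C1C=CC=C1
Why: Petasis methylenation of the lactone carbonyl through Cp2Ti=CH2 under non-acidic conditions should give the acid-sensitive exocyclic dienol ether without touching C6.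

Step 7
Reactants: 7 (S)-tert-butyl(dimethyl)[(2,2,4-trimethyl-6-methylidene-3,6-dihydro-2H-pyran-3-yl)methoxy]silane
Product: 9 (S)-4-({[tert-butyl(dimethyl)silyl]oxy}methyl)-3,5,5-trimethylcyclohex-2-en-1-one, via carbocation–aluminium dienolate zwitterion 8 (not isolated)
Conditions: Me2AlCl (1.2 equiv), CH2Cl2, −78 → −20 °C; then Et3N, aq NaHCO3
Reagents that add atoms: none
Why: Proposed new method: Me2AlCl binds the ring oxygen of 7 and the tertiary O–C1 bond ionises to zwitterion 8, a tertiary carbocation at C1 tethered to a cross-conjugated aluminium dienolate (C2=C3(OAl)–C4=C5), which collapses by C-alkylation at C2 to the cyclohexenone. The closest known reaction types are the Petasis–Ferrier rearrangement and the Lewis-acid-mediated 1,3 oxygen-to-carbon rearrangement of 6-substituted 2-methylidenetetrahydropyrans to cyclohexanones, together with Lewis-acid tert-alkylation of enol derivatives (Reetz alkylation) and the Fries-type O-to-C migration of tert-alkyl aryl ethers; new here are an unstabilised tertiary alkyl cation and a dienol ether. The carbocycle closes by a 6-(enolendo) C-alkylation through the array C2–C3–C4–C5–C6–C1, the two ends being held together by the cis C4=C5 bond inherited from the pyran. No new stereocentre is formed, because C1 carries two methyl groups, and C6 is not a reacting atom, so its configuration should be carried over unchanged. The step needs C- over O-recombination (the latter only regenerates 7) and ring closure faster than proton loss or 1,2-hydride shift from C6; the intramolecular ion pair, the low temperature and the absence of any base or proton source (Me2AlCl destroys adventitious acid as methane) are expected to secure this. Attack through C4 is excluded because it would close a four-membered ring.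

Step 8
Reactants: 9 (S)-4-({[tert-butyl(dimethyl)silyl]oxy}methyl)-3,5,5-trimethylcyclohex-2-en-1-one
Product: 10 (1S,4S)-4-({[tert-butyl(dimethyl)silyl]oxy}methyl)-3,5,5-trimethylcyclohex-2-en-1-ol
Conditions: LiBH(sec-Bu)3 (L-Selectride), THF, −78 °C; aq NH4Cl
Reagents that add atoms: none
Why: 1,2-Reduction of the β,β-disubstituted enone by a bulky hydride; with the C6 substituent pseudoaxial (A(1,2) strain with the C5 methyl), the axial methyl on C1 shields the syn face, so hydride should enter anti to it and give the pseudoaxial hydroxyl trans to the C6 substituent (3S), by analogy with 3,3,5-trimethylcyclohexanone.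

Step 9
Reactants: 10 (1S,4S)-4-({[tert-butyl(dimethyl)silyl]oxy}methyl)-3,5,5-trimethylcyclohex-2-en-1-ol
Product: 11 (1S,4S)-4-({[tert-butyl(dimethyl)silyl]oxy}methyl)-3,5,5-trimethylcyclohex-2-en-1-yl acetate
Conditions: Ac2O, pyridine, DMAP (cat.), CH2Cl2, rt
Reagents that add atoms: acetic anhydride, CC(=O)OC(C)=O
Why: Acetylation protects the allylic hydroxyl for the oxidation and olefination that follow.

Step 10
Reactants: 11 (1S,4S)-4-({[tert-butyl(dimethyl)silyl]oxy}methyl)-3,5,5-trimethylcyclohex-2-en-1-yl acetate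
Product: 12 (1S,4S)-4-(hydroxymethyl)-3,5,5-trimethylcyclohex-2-en-1-yl acetate
Conditions: HF·pyridine, pyridine, THF, 0 °C → rt
Reagents that add atoms: none
Why: Fluoride cleaves the primary silyl ether and leaves the secondary allylic acetate untouched.

Step 11
Reactants: 12 (1S,4S)-4-(hydroxymethyl)-3,5,5-trimethylcyclohex-2-en-1-yl acetate
Product: 13 (1S,4S)-4-formyl-3,5,5-trimethylcyclohex-2-en-1-yl acetate
Conditions: Dess–Martin periodinane, pyridine, CH2Cl2, 0 °C
Reagents that add atoms: none
Why: Dess–Martin oxidation under buffered, non-basic conditions should give the α-branched β,γ-unsaturated aldehyde without epimerisation at C6 or migration of the ring double bond.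

Step 12
Reactants: 13 (1S,4S)-4-formyl-3,5,5-trimethylcyclohex-2-en-1-yl acetate
Product: 14 (1S,4S)-3,5,5-trimethyl-4-[(1E)-3-oxobut-1-en-1-yl]cyclohex-2-en-1-yl acetate ((3S,6S)-3-acetoxy-α-ionone)
Conditions: Ph3P=CHC(O)CH3, toluene, 90 °C
Reagents that add atoms: 1-(triphenylphosphoranylidene)propan-2-one, CC(=O)C=P(c1ccccc1)(c1ccccc1)c1ccccc1
Why: Wittig olefination with a keto-stabilised, essentially non-basic ylide should give the (E)-enone (C7=C8) and leave the α-stereocentre intact.

Step 13
Reactants: 14 (1S,4S)-3,5,5-trimethyl-4-[(1E)-3-oxobut-1-en-1-yl]cyclohex-2-en-1-yl acetate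
Product: 15 (1S,4S)-4-[(1E)-3-hydroxy-3-methylpenta-1,4-dien-1-yl]-3,5,5-trimethylcyclohex-2-en-1-ol (both C9 carbinol epimers)
Conditions: CH2=CHMgBr (3.5 equiv), THF, −40 → 0 °C; aq NH4Cl
Reagents that add atoms: vinylmagnesium bromide, C=C[Mg]Br
Why: Vinyl Grignard adds 1,2 to the side-chain enone and the excess cleaves the acetate; the new C9 carbinol centre forms without control, which is immaterial.

Step 14
Reactants: 15 (1S,4S)-4-[(1E)-3-hydroxy-3-methylpenta-1,4-dien-1-yl]-3,5,5-trimethylcyclohex-2-en-1-ol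
Product: 16 {(2E,4E)-5-[(1S,4S)-4-hydroxy-2,6,6-trimethylcyclohex-2-en-1-yl]-3-methylpenta-2,4-dien-1-yl}triphenylphosphonium bromide
Conditions: PPh3·HBr (1.0 equiv), CH2Cl2, 0 °C → rt
Reagents that add atoms: triphenylphosphine hydrobromide, Br.c1ccc(cc1)P(c1ccccc1)c1ccccc1
Why: The doubly allylic tertiary alcohol ionises under the mild acid and triphenylphosphine attacks the unhindered terminus (SN1′ with allylic transposition) to give mainly the (9E)-salt; one equivalent of acid at low temperature is chosen so that the slower-ionising ring allylic alcohol is spared.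

Step 15
Reactants: 16 {(2E,4E)-5-[(1S,4S)-4-hydroxy-2,6,6-trimethylcyclohex-2-en-1-yl]-3-methylpenta-2,4-dien-1-yl}triphenylphosphonium bromide
Product: 17 {(2E,4E)-3-methyl-5-[(1S,4S)-2,6,6-trimethyl-4-[(triethylsilyl)oxy]cyclohex-2-en-1-yl]penta-2,4-dien-1-yl}triphenylphosphonium bromide
Conditions: Et3SiCl (1.2 equiv), imidazole (2.5 equiv), CH2Cl2, 0 °C → rt; wash with aq NaBr
Reagents that add atoms: chlorotriethylsilane, CC[Si](CC)(CC)Cl
Why: Silylation of the only hydroxyl marks the future ring B so that only ring A is oxidised later; imidazole is far too weak a base to deprotonate the allylic phosphonium salt, and the bromide wash keeps a single counter-ion.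

Step 16
Reactants: 17 the triethylsilyl-protected C15 phosphonium bromide; 18 (2E,4E,6E)-2,7-dimethylocta-2,4,6-trienedial
Product: 20 (3S,6S)-3-[(triethylsilyl)oxy]-12'-apo-ε-caroten-12'-al (C25 aldehyde carrying ring B), via silyloxy phosphonium ylide 19 (not isolated)
Conditions: 18 (2 equiv), 1,2-epoxybutane, reflux, 17 added in portions; then heptane, reflux (Z → E), chromatography
Reagents that add atoms: none
Why: Wittig reaction without added base (the epoxide traps HBr as the bromohydrin, so the silyl ether is not exposed to acid or alkoxide); excess dialdehyde should confine the reaction to one aldehyde group, and Z isomers at the new double bond (C11'=C12' in the numbering of the target) are converted to the all-E compound on heating.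

Step 17
Reactants: 20 (3S,6S)-3-[(triethylsilyl)oxy]-12'-apo-ε-caroten-12'-al; 16 the hydroxy C15 phosphonium bromide
Product: 22 (3S,6S,3'S,6'S)-3'-[(triethylsilyl)oxy]-ε,ε-caroten-3-ol, via hydroxy phosphonium ylide 21 (not isolated)
Conditions: 16 (1.3 equiv), 1,2-epoxybutane, reflux; then heptane, reflux (Z → E)
Reagents that add atoms: none
Why: A second Wittig reaction, now of the unprotected ylide with the C25 aldehyde, forms C11=C12 and completes the C40 chain with a free hydroxyl on ring A only; thermal isomerisation should give the all-E polyene.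

Step 18
Reactants: 22 (3S,6S,3'S,6'S)-3'-[(triethylsilyl)oxy]-ε,ε-caroten-3-ol
Product: 23 (6S,3'S,6'S)-3'-[(triethylsilyl)oxy]-ε,ε-caroten-3-one
Conditions: MnO2 (activated, excess), CH2Cl2, rt, dark, argon
Reagents that add atoms: none
Why: MnO2 oxidises only the free allylic alcohol of ring A to the enone under neutral conditions, which should keep the base-sensitive C6 centre (γ to the new ketone) intact.

Step 19
Reactants: 23 (6S,3'S,6'S)-3'-[(triethylsilyl)oxy]-ε,ε-caroten-3-one
Product: 24 (6S,3'S,6'S)-3'-hydroxy-ε,ε-caroten-3-one (target)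
Conditions: HF·pyridine, pyridine, THF, 0 °C
Reagents that add atoms: none
Why: Buffered fluoride removes the triethylsilyl ether without acid strong enough to ionise the ring B allylic alcohol or base strong enough to enolise ring A.

**Compound list**

1 | 3-methylbut-2-en-1-ol (prenol) | CC(C)=CCO | starting material
2 | (R)-(3,3-dimethyloxiran-2-yl)methanol | CC1(C)O[C@@H]1CO | intermediate
3 | (S)-3-methyl-2-(prop-1-en-2-yl)butane-1,3-diol | CC(C)(O)[C@H](CO)C(C)=C | intermediate
4 | (S)-3-({[tert-butyl(dimethyl)silyl]oxy}methyl)-2,4-dimethylpent-4-en-2-ol | CC(C)(O)[C@H](CO[Si](C)(C)C(C)(C)C)C(C)=C | intermediate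
5 | (S)-3-({[tert-butyl(dimethyl)silyl]oxy}methyl)-2,4-dimethylpent-4-en-2-yl prop-2-enoate | C=CC(=O)OC(C)(C)[C@H](CO[Si](C)(C)C(C)(C)C)C(C)=C | intermediate
6 | (S)-5-({[tert-butyl(dimethyl)silyl]oxy}methyl)-4,6,6-trimethyl-5,6-dihydro-2H-pyran-2-one | O=C1C=C(C)[C@@H](CO[Si](C)(C)C(C)(C)C)C(C)(C)O1 | intermediate
7 | (S)-tert-butyl(dimethyl)[(2,2,4-trimethyl-6-methylidene-3,6-dihydro-2H-pyran-3-yl)methoxy]silane | C=C1C=C(C)[C@@H](CO[Si](C)(C)C(C)(C)C)C(C)(C)O1 | intermediate
8 | zwitterion of the C1 tertiary carbocation and the chlorodimethylaluminium dienolate (formed in the flask, not isolated) | C=C(O[Al-](C)(C)Cl)/C=C(/C)[C@@H](CO[Si](C)(C)C(C)(C)C)[C+](C)C | intermediate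
9 | (S)-4-({[tert-butyl(dimethyl)silyl]oxy}methyl)-3,5,5-trimethylcyclohex-2-en-1-one | CC1=CC(=O)CC(C)(C)[C@@H]1CO[Si](C)(C)C(C)(C)C | intermediate
10 | (1S,4S)-4-({[tert-butyl(dimethyl)silyl]oxy}methyl)-3,5,5-trimethylcyclohex-2-en-1-ol | CC(C)(C)[Si](C)(C)OC[C@@H]1C(C)=C[C@@H](O)CC1(C)C | intermediate
11 | (1S,4S)-4-({[tert-butyl(dimethyl)silyl]oxy}methyl)-3,5,5-trimethylcyclohex-2-en-1-yl acetate | CC(C)(C)[Si](C)(C)OC[C@@H]1C(C)=C[C@@H](OC(C)=O)CC1(C)C | intermediate
12 | (1S,4S)-4-(hydroxymethyl)-3,5,5-trimethylcyclohex-2-en-1-yl acetate | OC[C@@H]1C(C)=C[C@@H](OC(C)=O)CC1(C)C | intermediate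
13 | (1S,4S)-4-formyl-3,5,5-trimethylcyclohex-2-en-1-yl acetate | O=C[C@@H]1C(C)=C[C@@H](OC(C)=O)CC1(C)C | intermediate
14 | (1S,4S)-3,5,5-trimethyl-4-[(1E)-3-oxobut-1-en-1-yl]cyclohex-2-en-1-yl acetate | CC(=O)/C=C/[C@@H]1C(C)=C[C@@H](OC(C)=O)CC1(C)C | intermediate
15 | (1S,4S)-4-[(1E)-3-hydroxy-3-methylpenta-1,4-dien-1-yl]-3,5,5-trimethylcyclohex-2-en-1-ol (C9 epimers) | C=CC(C)(O)/C=C/[C@@H]1C(C)=C[C@@H](O)CC1(C)C | intermediate
16 | {(2E,4E)-5-[(1S,4S)-4-hydroxy-2,6,6-trimethylcyclohex-2-en-1-yl]-3-methylpenta-2,4-dien-1-yl}triphenylphosphonium bromide | [Br-].c1ccccc1[P+](c1ccccc1)(c1ccccc1)C/C=C(C)/C=C/[C@@H]1C(C)=C[C@@H](O)CC1(C)C | intermediate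
17 | {(2E,4E)-3-methyl-5-[(1S,4S)-2,6,6-trimethyl-4-[(triethylsilyl)oxy]cyclohex-2-en-1-yl]penta-2,4-dien-1-yl}triphenylphosphonium bromide | [Br-].c1ccccc1[P+](c1ccccc1)(c1ccccc1)C/C=C(C)/C=C/[C@@H]1C(C)=C[C@@H](O[Si](CC)(CC)CC)CC1(C)C | intermediate
18 | (2E,4E,6E)-2,7-dimethylocta-2,4,6-trienedial | O=C/C(C)=C/C=C/C=C(C)/C=O | starting material
19 | {(2E,4E)-3-methyl-5-[(1S,4S)-2,6,6-trimethyl-4-[(triethylsilyl)oxy]cyclohex-2-en-1-yl]penta-2,4-dien-1-ylidene}triphenylphosphorane (formed in the flask, not isolated) | c1ccccc1P(c1ccccc1)(c1ccccc1)=C/C=C(C)/C=C/[C@@H]1C(C)=C[C@@H](O[Si](CC)(CC)CC)CC1(C)C | intermediate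
20 | (3S,6S)-3-[(triethylsilyl)oxy]-12'-apo-ε-caroten-12'-al | O=C/C(C)=C/C=C/C=C(C)/C=C/C=C(C)/C=C/[C@@H]1C(C)=C[C@@H](O[Si](CC)(CC)CC)CC1(C)C | intermediate
21 | {(2E,4E)-5-[(1S,4S)-4-hydroxy-2,6,6-trimethylcyclohex-2-en-1-yl]-3-methylpenta-2,4-dien-1-ylidene}triphenylphosphorane (formed in the flask, not isolated) | c1ccccc1P(c1ccccc1)(c1ccccc1)=C/C=C(C)/C=C/[C@@H]1C(C)=C[C@@H](O)CC1(C)C | intermediate
22 | (3S,6S,3'S,6'S)-3'-[(triethylsilyl)oxy]-ε,ε-caroten-3-ol | CC1=C[C@@H](O)CC(C)(C)[C@@H]1/C=C/C(C)=C/C=C/C(C)=C/C=C/C=C(C)/C=C/C=C(C)/C=C/[C@@H]1C(C)=C[C@@H](O[Si](CC)(CC)CC)CC1(C)C | intermediate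
23 | (6S,3'S,6'S)-3'-[(triethylsilyl)oxy]-ε,ε-caroten-3-one | CC1=CC(=O)CC(C)(C)[C@@H]1/C=C/C(C)=C/C=C/C(C)=C/C=C/C=C(C)/C=C/C=C(C)/C=C/[C@@H]1C(C)=C[C@@H](O[Si](CC)(CC)CC)CC1(C)C | intermediate
24 | (6S,3'S,6'S)-3'-hydroxy-ε,ε-caroten-3-one | CC1=CC(=O)CC(C)(C)[C@@H]1/C=C/C(C)=C/C=C/C(C)=C/C=C/C=C(C)/C=C/C=C(C)/C=C/[C@@H]1C(C)=C[C@@H](O)CC1(C)C | target

**Step count**

Total steps: 19. Longest linear sequence: 19 steps (1 to 24 through 16, 17, 20, 22 and 23; the unsilylated part of salt 16 re-enters at step 17, so there is no separate branch).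

**Steps most likely to fail**

Step 7 (key step). The tertiary cation may be lost before the C1–C2 bond forms: by proton loss or 1,2-hydride shift from C6 (which erases the stereocentre), by methyl transfer from aluminium, or by acid isomerisation of the exocyclic enol ether into the ring.

The fallback sets out from 7 and forms the same bond by known chemistry at the cost of a resolution. A trace of pyridinium p-toluenesulfonate in benzene isomerises 7 to the endocyclic 2H-pyran tert-butyl(dimethyl)[(2,2,4,6-tetramethyl-2H-pyran-3-yl)methoxy]silane F1, which is in electrocyclic equilibrium with its open valence isomer (3Z)-5-({[tert-butyl(dimethyl)silyl]oxy}methyl)-4,6-dimethylhepta-3,5-dien-2-one F2. KOt-Bu in t-BuOH/THF deprotonates the methyl ketone and the trienolate closes C1–C2 by the isophorone-type 6π closure, giving after equilibration the racemic ketone rac-4-({[tert-butyl(dimethyl)silyl]oxy}methyl)-3,5,5-trimethylcyclohex-2-en-1-one F3. LiBH(sec-Bu)3 should give the racemic trans alcohol rac-(1S*,4S*)-4-({[tert-butyl(dimethyl)silyl]oxy}methyl)-3,5,5-trimethylcyclohex-2-en-1-ol F4. Esterification with (S)-2-methoxy-2-phenylacetic acid (DCC, DMAP) gives two diastereomers to be separated by chromatography: the (1S,4S)-configured ester F5 and the (1R,4R)-configured ester F6. Hydrolysis of F5 (LiOH, THF/H2O) comes back to the route at 10.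

Step 2. The cuprate may fail to attack C2, which is flanked by a fully substituted carbon, so that bromide opening at the tertiary carbon, Payne rearrangement or base-induced isomerisation of the epoxide take over.

The fallback sets out from 2 and replaces the vinyl cuprate by a slim sp nucleophile and the metathesis by a conjugate methylation. Silylation (TBSCl, imidazole) gives (R)-tert-butyl[(3,3-dimethyloxiran-2-yl)methoxy]dimethylsilane F7. Lithium acetylide–ethylenediamine complex in DMSO should open it at C2 with inversion to (S)-3-({[tert-butyl(dimethyl)silyl]oxy}methyl)-2-methylpent-4-yn-2-ol F8. Double deprotonation (n-BuLi, 2 equiv) and methyl chloroformate give methyl (S)-4-({[tert-butyl(dimethyl)silyl]oxy}methyl)-5-hydroxy-5-methylhex-2-ynoate F9. Me2CuLi (THF, −78 °C) adds syn across the ynoate, and the resulting (Z)-β-methyl enoate, with the ester cis to the carbinol arm, lactonises to 6, where the route is rejoined.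

Step 12. Attack on the neopentyl-type aldehyde may be slow, which would let epimerisation at C6 or shift of the ring double bond into conjugation with the aldehyde compete.

The fallback sets out from 13 and builds the enone in two stages without a phosphorus ylide. A Mukaiyama aldol addition of 2-(trimethylsilyloxy)propene (BF3·OEt2, CH2Cl2, −78 °C) gives, after aqueous work-up, (1S,4S)-4-(1-hydroxy-3-oxobutyl)-3,5,5-trimethylcyclohex-2-en-1-yl acetate F10. Mesylation (MsCl, Et3N, 0 °C) gives (1S,4S)-4-[1-(methanesulfonyloxy)-3-oxobutyl]-3,5,5-trimethylcyclohex-2-en-1-yl acetate F11, which is eliminated in the same flask with DBU to the (E)-enone 14, where the route is rejoined.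

**Further compounds**

F1 | step 7 | tert-butyl(dimethyl)[(2,2,4,6-tetramethyl-2H-pyran-3-yl)methoxy]silane | CC1=CC(C)=C(CO[Si](C)(C)C(C)(C)C)C(C)(C)O1
F2 | step 7 | (3Z)-5-({[tert-butyl(dimethyl)silyl]oxy}methyl)-4,6-dimethylhepta-3,5-dien-2-one | CC(=O)/C=C(/C)C(CO[Si](C)(C)C(C)(C)C)=C(C)C
F3 | step 7 | rac-4-({[tert-butyl(dimethyl)silyl]oxy}methyl)-3,5,5-trimethylcyclohex-2-en-1-one (both enantiomers) | CC1=CC(=O)CC(C)(C)[C@@H]1CO[Si](C)(C)C(C)(C)C.CC1=CC(=O)CC(C)(C)[C@H]1CO[Si](C)(C)C(C)(C)C
F4 | step 7 | rac-(1S*,4S*)-4-({[tert-butyl(dimethyl)silyl]oxy}methyl)-3,5,5-trimethylcyclohex-2-en-1-ol (both enantiomers) | CC(C)(C)[Si](C)(C)OC[C@@H]1C(C)=C[C@@H](O)CC1(C)C.CC(C)(C)[Si](C)(C)OC[C@H]1C(C)=C[C@H](O)CC1(C)C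
F5 | step 7 | (1S,4S)-4-({[tert-butyl(dimethyl)silyl]oxy}methyl)-3,5,5-trimethylcyclohex-2-en-1-yl (S)-2-methoxy-2-phenylacetate | CC(C)(C)[Si](C)(C)OC[C@@H]1C(C)=C[C@@H](OC(=O)[C@@H](OC)c2ccccc2)CC1(C)C
F6 | step 7 | (1R,4R)-4-({[tert-butyl(dimethyl)silyl]oxy}methyl)-3,5,5-trimethylcyclohex-2-en-1-yl (S)-2-methoxy-2-phenylacetate | CC(C)(C)[Si](C)(C)OC[C@H]1C(C)=C[C@H](OC(=O)[C@@H](OC)c2ccccc2)CC1(C)C
F7 | step 2 | (R)-tert-butyl[(3,3-dimethyloxiran-2-yl)methoxy]dimethylsilane | CC1(C)O[C@@H]1CO[Si](C)(C)C(C)(C)C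
F8 | step 2 | (S)-3-({[tert-butyl(dimethyl)silyl]oxy}methyl)-2-methylpent-4-yn-2-ol | CC(C)(O)[C@H](CO[Si](C)(C)C(C)(C)C)C#C
F9 | step 2 | methyl (S)-4-({[tert-butyl(dimethyl)silyl]oxy}methyl)-5-hydroxy-5-methylhex-2-ynoate | CC(C)(O)[C@H](CO[Si](C)(C)C(C)(C)C)C#CC(=O)OC
F10 | step 12 | (1S,4S)-4-(1-hydroxy-3-oxobutyl)-3,5,5-trimethylcyclohex-2-en-1-yl acetate (carbinol epimers) | CC(=O)CC(O)[C@@H]1C(C)=C[C@@H](OC(C)=O)CC1(C)C
F11 | step 12 | (1S,4S)-4-[1-(methanesulfonyloxy)-3-oxobutyl]-3,5,5-trimethylcyclohex-2-en-1-yl acetate (carbinol epimers) | CC(=O)CC(OS(C)(=O)=O)[C@@H]1C(C)=C[C@@H](OC(C)=O)CC1(C)C
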